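Everything rests on disconnecting the angular methyl C14 from quaternary C10 at the ring A/ring B fusion. Its neighbour C5 ends as the hydroperoxide carbon and has to be olefinic first, so C14 is installed as the methylene of a three-membered ring spanning C5 and C10. A single alcohol-directed methylene transfer to the tetrasubstituted C5=C10 bond makes C10–C14 plus a sacrificial C5–C14 bond and fixes C10, the centre to which C3, C5, C7 and C8 are later related. The substrate is the (4S)-Δ5(10)-octalin-4β-ol obtained by Birch reduction of an anisole, its former methoxy carbon C8 masked as a dioxolane. Radical cleavage of C5–C14 later releases the methyl and the Δ4 alkene for the closing ene oxygenation.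

Key step: step 4

Remark: eudesmane numbering is used (C14 = methyl on C10, C15 = carbon on C4, C11–C13 = acrylate unit); the target SMILES is read as 3α-angeloyloxy, 5α-hydroperoxy, 7β side chain, 8β-acetoxy, 10β-methyl (3R,5S,7R,8R,10R), so the C3 oxygen has to enter anti to C14.

Step 1
Reactants: 1 6-methoxy-1-tetralone
Product: 2 (S)-6-methoxy-1,2,3,4-tetrahydronaphthalen-1-ol
Conditions: RuCl(p-cymene)[(S,S)-TsDPEN] (1 mol %), HCO2H/Et3N (5:2), 40 °C
Reagents that add atoms: none
Why: Noyori–Ikariya asymmetric transfer hydrogenation, in which the (S,S)-configured Ru–H/N–H catalyst delivers hydride to one face of the aryl ketone through its six-membered transition state and should give the (S)-carbinol that becomes the 4β-hydroxyl.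

Step 2
Reactants: 2 (S)-6-methoxy-1,2,3,4-tetrahydronaphthalen-1-ol
Product: 4 (S)-6-methoxy-1,2,3,4,5,8-hexahydronaphthalen-1-ol, via lithium alkoxide 3 (not isolated)
Conditions: n-BuLi, THF, −78 °C; then Li, NH3(l), t-BuOH, −78 to −40 °C; solid NH4Cl
Reagents that add atoms: none
Why: Birch reduction, in which the pre-formed benzylic alkoxide resists C–O hydrogenolysis and the anisole ring should be reduced to the 2,5-dihydro compound with its alkenes at the methoxy carbon (C7=C8) and at the ring fusion (C5=C10), the carbinol centre being untouched.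

Step 3
Reactants: 4 (S)-6-methoxy-1,2,3,4,5,8-hexahydronaphthalen-1-ol; 5 ethylene glycol
Product: 6 Δ5(10)-octalin-4β-ol with C8 as its dioxolane
Conditions: HOCH2CH2OH, PPTS (cat.), THF, 0 °C to rt
Reagents that add atoms: ethylene glycol OCCO
Why: Acid-catalysed transketalisation of an enol ether, in which C7 protonation gives the C8 oxocarbenium ion that the diol captures and closes with loss of methanol, under acid too weak to move the C5=C10 bond or ionise the allylic alcohol.

Step 4
Reactants: 6 Δ5(10)-octalin-4β-ol with C8 as its dioxolane; 7 diiodomethane; 8 diethylzinc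
Product: 10 5β,10β-methanodecalin-4β-ol with C8 dioxolane, via ethylzinc alkoxide 9 (not isolated)
Conditions: Et2Zn, then CH2I2, CH2Cl2, −10 °C to rt
Reagents that add atoms: diiodomethane ICI
Why: Diethylzinc deprotonates the C4 hydroxyl, and the resulting ethylzinc alkoxide coordinates the iodomethylzinc species formed from CH2I2 and hands its methylene intramolecularly to the neighbouring C5=C10 bond, so that C10–C14 and C5–C14 form in one concerted syn addition. The closest known reaction is the hydroxyl-directed Simmons–Smith cyclopropanation (Furukawa variant) of 2-cyclohexen-1-ols, including octalinols with a tetrasubstituted ring-fusion alkene. The ring C5–C10–C14 closes by (2+1) methylene transfer to the alkene and not by a stepwise cyclisation. Both new stereocentres, C5 and C10, are controlled by the 4β-oxygen, because the methylene arrives on the face that carries the alkoxide and the bridge is therefore β. Only facial selectivity is needed, since there is a single alkene, and the allylic zinc alkoxide one bond from C5 should outweigh the remote C8 dioxolane oxygens, which lie on both faces, while also speeding attack on the hindered but electron-rich alkene.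

Step 5
Reactants: 10 5β,10β-methanodecalin-4β-ol with C8 dioxolane
Product: 11 5β,10β-methanodecalin-4-one with C8 dioxolane
Conditions: (n-Pr4N)RuO4 (cat.), N-methylmorpholine N-oxide, 4 Å sieves, CH2Cl2, rt
Reagents that add atoms: none
Why: Ley–Griffith oxidation, a neutral catalytic perruthenate oxidation that should convert the secondary cyclopropyl carbinol into the ketone without acid that could open the cyclopropylcarbinyl system or the dioxolane.

Step 6
Reactants: 11 5β,10β-methanodecalin-4-one with C8 dioxolane; 12 3-phenyl-2-(phenylsulfonyl)oxaziridine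
Product: 14 3α-hydroxy-5β,10β-methanodecalin-4-one with C8 dioxolane, via potassium enolate 13 (not isolated)
Conditions: KN(SiMe3)2, THF, −78 °C; then 12, −78 °C; aq. NH4Cl
Reagents that add atoms: 3-phenyl-2-(phenylsulfonyl)oxaziridine O=S(=O)(N1OC1c1ccccc1)c1ccccc1
Why: Davis enolate oxidation, in which the ketone can enolise only toward C3 because C5 is quaternary, and the oxaziridine should transfer oxygen to the enolate face anti to the β-methano bridge, whose inward C14–H lies over ring A, setting the 3α-hydroxyl.

Step 7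
Reactants: 14 3α-hydroxy-5β,10β-methanodecalin-4-one with C8 dioxolane; 15 tert-butyldimethylsilyl chloride
Product: 16 3α-(tert-butyldimethylsilyloxy)-5β,10β-methanodecalin-4-one with C8 dioxolane
Conditions: t-BuMe2SiCl, imidazole, DMF, rt to 40 °C
Reagents that add atoms: tert-butyldimethylsilyl chloride CC(C)(C)[Si](C)(C)Cl
Why: Imidazole-promoted silyl ether formation, a non-acidic protection that leaves the dioxolane and the C3 centre intact and gives an ether able to survive the later amide bases, hydride and aqueous hydroxide.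

Step 8
Reactants: 16 3α-(tert-butyldimethylsilyloxy)-5β,10β-methanodecalin-4-one with C8 dioxolane; 17 dimethyltitanocene Cp2TiMe2
Product: 18 4-methylidene-3α-(tert-butyldimethylsilyloxy)-5β,10β-methanodecalin with C8 dioxolane
Conditions: Cp2TiMe2, toluene, 70 °C, dark
Reagents that add atoms: dimethyltitanocene C[Ti](C)(C1C=CC=C1)C1C=CC=C1
Why: Petasis methylenation, in which the titanium methylidene formed on heating converts the hindered, enolisable C4 ketone into the exocyclic alkene through an oxatitanacyclobutane without base, so C3 should not epimerise while C15 is installed.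

Step 9
Reactants: 18 4-methylidene-3α-(tert-butyldimethylsilyloxy)-5β,10β-methanodecalin with C8 dioxolane
Product: 19 3α-(tert-butyldimethylsilyloxy)-11,12,13-trinoreudesm-4-en-8-one ethylene ketal
Conditions: Mn(dpm)3 (cat., dpm = 2,2,6,6-tetramethylheptane-3,5-dionate), PhSiH3, t-BuOOH, i-PrOH, degassed, rt
Reagents that add atoms: none
Why: Metal-hydride hydrogen-atom-transfer hydrogenation (Mukaiyama type), in which Mn–H adds a hydrogen atom to C15, the tertiary C4 cyclopropylcarbinyl radical opens the exocyclic C5–C14 bond that overlaps its half-filled orbital (as norcaranyl radical clocks do), and the primary C14 radical is reduced to the 10β-methyl, giving the Δ4 alkene with no new stereocentre and sparing the dioxolane and silyl ether that a Lewis-acidic iodide opening such as Me3SiI would attack.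

Step 10
Reactants: 19 3α-(tert-butyldimethylsilyloxy)-11,12,13-trinoreudesm-4-en-8-one ethylene ketal; 20 water
Product: 21 3α-(tert-butyldimethylsilyloxy)-11,12,13-trinoreudesm-4-en-8-one
Conditions: PPTS, acetone/H2O (9:1), 40 °C
Reagents that add atoms: water O
Why: Acid-catalysed ketal hydrolysis with a weak pyridinium acid, which should free the C8 ketone while the tetrasubstituted alkene cannot move into conjugation and the hindered secondary silyl ether tolerates the buffered medium.

Step 11
Reactants: 21 3α-(tert-butyldimethylsilyloxy)-11,12,13-trinoreudesm-4-en-8-one; 22 methyl bromoacetate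
Product: 25 methyl 3α-(tert-butyldimethylsilyloxy)-8-oxo-13-noreudesm-4-en-12-oate (C7 side chain β), via lithium enolate 23 (not isolated), via 7α-epimer 24 (not isolated)
Conditions: LiN(i-Pr)2, THF, −78 °C; BrCH2CO2Me, DMPU, −78 to −30 °C; then NaOMe (cat.), MeOH, 0 °C
Reagents that add atoms: methyl bromoacetate COC(=O)CBr
Why: Kinetic enolate alkylation, in which the amide base removes the less hindered C7 proton (C9 is flanked by quaternary C10), the enolate is alkylated by the bromoacetate, and catalytic methoxide then equilibrates C7 so that the side chain should end equatorial (β).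

Step 12
Reactants: 25 methyl 3α-(tert-butyldimethylsilyloxy)-8-oxo-13-noreudesm-4-en-12-oate
Product: 27 3α-(tert-butyldimethylsilyloxy)-13-noreudesm-4-en-12,8β-olide (cis-fused γ-lactone), via hydroxy ester 26 (not isolated)
Conditions: LiBH(s-Bu)3, THF, −78 °C; aq. NH4Cl; then PPTS (cat.), CH2Cl2, rt
Reagents that add atoms: none
Why: Diastereoselective hydride reduction followed by lactonisation, in which the axial (β) trajectory at C8 is blocked by the syn-axial C14 methyl so that hydride enters equatorially and gives the axial 8β-alcohol, which is cis to the C7 acetate arm and should close to the cis-fused lactone.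

Step 13
Reactants: 27 3α-(tert-butyldimethylsilyloxy)-13-noreudesm-4-en-12,8β-olide; 28 dimethyl(methylidene)ammonium iodide
Product: 32 3α-(tert-butyldimethylsilyloxy)eudesma-4,11(13)-dien-12,8β-olide, via lactone enolate 29 (not isolated), via Mannich base 30 (not isolated), via methiodide 31 (not isolated)
Conditions: LiN(i-Pr)2, THF, −78 °C; CH2=NMe2+ I−, −78 °C to rt; MeI, THF, rt; then aq. NaHCO3, EtOAc, rt
Reagents that add atoms: dimethyl(methylidene)ammonium iodide C=[N+](C)C.[I-]
Why: Lactone α-methylenation by Mannich reaction and Hofmann-type elimination, in which the lactone enolate adds to the iminium salt, N-methylation turns the amine into a leaving group and mild base expels trimethylamine to give the C11=C13 methylene without touching C7 or C8.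

Step 14
Reactants: 32 3α-(tert-butyldimethylsilyloxy)eudesma-4,11(13)-dien-12,8β-olide; 33 lithium hydroxide; 34 (trimethylsilyl)diazomethane
Product: 36 methyl 8β-hydroxy-3α-(tert-butyldimethylsilyloxy)eudesma-4,11(13)-dien-12-oate, via hydroxy acid 35 (not isolated)
Conditions: LiOH, THF/H2O, 0 °C to rt; cold dilute HCl to pH 5, extract; Me3SiCHN2, toluene/MeOH, 0 °C
Reagents that add atoms: lithium hydroxide [Li+].[OH-]; (trimethylsilyl)diazomethane C[Si](C)(C)C=[N+]=[N-]
Why: Saponification and diazoalkane esterification, in which hydroxide opens the lactone at the acyl carbon with C8 retained, cautious acidification gives the cis-hydroxy acid (acids of this alantolic type are isolable), and the neutral, fast methylation of the carboxylic acid should outrun relactonisation.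

Step 15
Reactants: 36 methyl 8β-hydroxy-3α-(tert-butyldimethylsilyloxy)eudesma-4,11(13)-dien-12-oate; 37 acetic anhydride
Product: 38 methyl 8β-acetoxy-3α-(tert-butyldimethylsilyloxy)eudesma-4,11(13)-dien-12-oate
Conditions: Ac2O, DMAP, Et3N, CH2Cl2, 0 °C to rt
Reagents that add atoms: acetic anhydride CC(=O)OC(C)=O
Why: DMAP-catalysed acetylation (nucleophilic acyl-transfer catalysis), which should cap the hindered axial 8β-hydroxyl and thereby remove the path back to the lactone, the silyl ether and acrylate being inert.

Step 16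
Reactants: 38 methyl 8β-acetoxy-3α-(tert-butyldimethylsilyloxy)eudesma-4,11(13)-dien-12-oate
Product: 39 methyl 8β-acetoxy-3α-hydroxyeudesma-4,11(13)-dien-12-oate
Conditions: HF·pyridine, pyridine/THF, 0 °C to rt
Reagents that add atoms: none
Why: Fluoride-mediated desilylation with pyridine-buffered HF, which should remove the C3 silyl ether without the ester cleavage, acyl migration or conjugate addition that basic fluoride sources can cause and without ionising the allylic alcohol.

Step 17
Reactants: 39 methyl 8β-acetoxy-3α-hydroxyeudesma-4,11(13)-dien-12-oate; 40 angelic acid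
Product: 41 methyl 8β-acetoxy-3α-angeloyloxyeudesma-4,11(13)-dien-12-oate
Conditions: 2,4,6-Cl3C6H2COCl, Et3N, toluene, rt; then 39, 75 °C
Reagents that add atoms: angelic acid C/C=C(/C)C(=O)O
Why: Yamaguchi esterification run without DMAP, in which the alcohol attacks the angeloyl carbonyl of the mixed anhydride (the aroyl carbonyl is shielded by its two ortho chlorines) with retention at C3, and the absence of a nucleophilic catalyst should prevent Z-to-E isomerisation to the tiglate.

Step 18
Reactants: 41 methyl 8β-acetoxy-3α-angeloyloxyeudesma-4,11(13)-dien-12-oate; 42 dioxygen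
Product: 43 methyl 8β-acetoxy-3α-angeloyloxy-5α-hydroperoxyeudesma-4(15),11(13)-dien-12-oate (CNP0116769.2)
Conditions: O2, tetraphenylporphyrin (cat.), visible light, CH2Cl2, −20 °C
Reagents that add atoms: dioxygen O=O
Why: Schenck ene reaction of singlet oxygen, which should attack the electron-rich tetrasubstituted C4=C5 bond from the α face anti to the axial C14 methyl, where only the C15 hydrogens are aligned for abstraction (C3 has no α-hydrogen and the 6α-hydrogen lies in the alkene plane), so that oxygen bonds to C5, the alkene moves to C4=C15 and the 5α-hydroperoxide is set while the electron-poor angelate and acrylate alkenes stay untouched.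

Compound list
1 | 6-methoxy-1-tetralone | COc1ccc2c(c1)CCCC2=O | starting material
2 | (S)-6-methoxy-1,2,3,4-tetrahydronaphthalen-1-ol | COc1ccc2c(c1)CCC[C@@H]2O | intermediate
3 | lithium alkoxide of 2 | COc1ccc2c(c1)CCC[C@@H]2[O-].[Li+] | intermediate
4 | (S)-6-methoxy-1,2,3,4,5,8-hexahydronaphthalen-1-ol (C4 carbinol, C5=C10, C7=C8 methyl enol ether) | COC1=CCC2=C(C1)CCC[C@@H]2O | intermediate
5 | ethylene glycol | OCCO | starting material
6 | Δ5(10)-octalin-4β-ol with C8 as its dioxolane; (5'S)-3',4',5',6',7',8'-hexahydro-1'H-spiro[1,3-dioxolane-2,2'-naphthalen]-5'-ol | C1CC2=C(CC13OCCO3)CCC[C@@H]2O | intermediate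
7 | diiodomethane | ICI | starting material
8 | diethylzinc | CC[Zn]CC | starting material
9 | ethylzinc alkoxide of 6 | C1CC2=C(CC13OCCO3)CCC[C@@H]2O[Zn]CC | intermediate
10 | 5β,10β-methanodecalin-4β-ol with C8 dioxolane (cyclopropane C5–C10–C14 syn to the hydroxyl) | C1C[C@@]23C[C@]2(CC14OCCO4)CCC[C@@H]3O | intermediate
11 | 5β,10β-methanodecalin-4-one with C8 dioxolane | C1C[C@@]23C[C@]2(CC14OCCO4)CCCC3=O | intermediate
12 | 3-phenyl-2-(phenylsulfonyl)oxaziridine | O=S(=O)(N1OC1c1ccccc1)c1ccccc1 | starting material
13 | potassium C3=C4 enolate of 11 | C1C[C@@]23C[C@]2(CC14OCCO4)CCC=C3[O-].[K+] | intermediate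
14 | 3α-hydroxy-5β,10β-methanodecalin-4-one with C8 dioxolane | C1C[C@@]23C[C@]2(CC14OCCO4)CC[C@@H](O)C3=O | intermediate
15 | tert-butyldimethylsilyl chloride | CC(C)(C)[Si](C)(C)Cl | starting material
16 | 3α-(tert-butyldimethylsilyloxy)-5β,10β-methanodecalin-4-one with C8 dioxolane | C1C[C@@]23C[C@]2(CC14OCCO4)CC[C@@H](O[Si](C)(C)C(C)(C)C)C3=O | intermediate
17 | dimethyltitanocene Cp2TiMe2 | C[Ti](C)(C1C=CC=C1)C1C=CC=C1 | starting material
18 | 4-methylidene-3α-(tert-butyldimethylsilyloxy)-5β,10β-methanodecalin with C8 dioxolane | C1C[C@@]23C[C@]2(CC14OCCO4)CC[C@@H](O[Si](C)(C)C(C)(C)C)C3=C | intermediate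
19 | 3α-(tert-butyldimethylsilyloxy)-11,12,13-trinoreudesm-4-en-8-one ethylene ketal | C[C@]12CC[C@@H](O[Si](C)(C)C(C)(C)C)C(C)=C1CCC3(OCCO3)C2 | intermediate
20 | water | O | starting material
21 | 3α-(tert-butyldimethylsilyloxy)-11,12,13-trinoreudesm-4-en-8-one | C[C@]12CC[C@@H](O[Si](C)(C)C(C)(C)C)C(C)=C1CCC(=O)C2 | intermediate
22 | methyl bromoacetate | COC(=O)CBr | starting material
23 | lithium C7=C8 enolate of 21 | C[C@]12CC[C@@H](O[Si](C)(C)C(C)(C)C)C(C)=C1CC=C([O-])C2.[Li+] | intermediate
24 | 7α-epimer of 25 (axial side chain) | C[C@]12CC[C@@H](O[Si](C)(C)C(C)(C)C)C(C)=C1C[C@@H](CC(=O)OC)C(=O)C2 | intermediate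
25 | methyl 3α-(tert-butyldimethylsilyloxy)-8-oxo-13-noreudesm-4-en-12-oate (7β side chain) | C[C@]12CC[C@@H](O[Si](C)(C)C(C)(C)C)C(C)=C1C[C@H](CC(=O)OC)C(=O)C2 | intermediate
26 | methyl 8β-hydroxy-3α-(tert-butyldimethylsilyloxy)-13-noreudesm-4-en-12-oate | C[C@]12CC[C@@H](O[Si](C)(C)C(C)(C)C)C(C)=C1C[C@H](CC(=O)OC)[C@H](O)C2 | intermediate
27 | 3α-(tert-butyldimethylsilyloxy)-13-noreudesm-4-en-12,8β-olide | C[C@]12CC[C@@H](O[Si](C)(C)C(C)(C)C)C(C)=C1C[C@@H]3CC(=O)O[C@@H]3C2 | intermediate
28 | dimethyl(methylidene)ammonium iodide | C=[N+](C)C.[I-] | starting material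
29 | lithium enolate of lactone 27 | C[C@]12CC[C@@H](O[Si](C)(C)C(C)(C)C)C(C)=C1C[C@@H]3C=C([O-])O[C@@H]3C2.[Li+] | intermediate
30 | 13-(dimethylamino)-3α-(tert-butyldimethylsilyloxy)eudesm-4-en-12,8β-olide (C11 epimers) | C[C@]12CC[C@@H](O[Si](C)(C)C(C)(C)C)C(C)=C1C[C@@H]3C(CN(C)C)C(=O)O[C@@H]3C2 | intermediate
31 | N-methyl ammonium iodide of 30 | C[C@]12CC[C@@H](O[Si](C)(C)C(C)(C)C)C(C)=C1C[C@@H]3C(C[N+](C)(C)C)C(=O)O[C@@H]3C2.[I-] | intermediate
32 | 3α-(tert-butyldimethylsilyloxy)eudesma-4,11(13)-dien-12,8β-olide | C[C@]12CC[C@@H](O[Si](C)(C)C(C)(C)C)C(C)=C1C[C@@H]3C(=C)C(=O)O[C@@H]3C2 | intermediate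
33 | lithium hydroxide | [Li+].[OH-] | starting material
34 | (trimethylsilyl)diazomethane | C[Si](C)(C)C=[N+]=[N-] | starting material
35 | 8β-hydroxy-3α-(tert-butyldimethylsilyloxy)eudesma-4,11(13)-dien-12-oic acid | C[C@]12CC[C@@H](O[Si](C)(C)C(C)(C)C)C(C)=C1C[C@H](C(=C)C(=O)O)[C@H](O)C2 | intermediate
36 | methyl 8β-hydroxy-3α-(tert-butyldimethylsilyloxy)eudesma-4,11(13)-dien-12-oate | C[C@]12CC[C@@H](O[Si](C)(C)C(C)(C)C)C(C)=C1C[C@H](C(=C)C(=O)OC)[C@H](O)C2 | intermediate
37 | acetic anhydride | CC(=O)OC(C)=O | starting material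
38 | methyl 8β-acetoxy-3α-(tert-butyldimethylsilyloxy)eudesma-4,11(13)-dien-12-oate | C[C@]12CC[C@@H](O[Si](C)(C)C(C)(C)C)C(C)=C1C[C@H](C(=C)C(=O)OC)[C@H](OC(C)=O)C2 | intermediate
39 | methyl 8β-acetoxy-3α-hydroxyeudesma-4,11(13)-dien-12-oate | C[C@]12CC[C@@H](O)C(C)=C1C[C@H](C(=C)C(=O)OC)[C@H](OC(C)=O)C2 | intermediate
40 | angelic acid, (Z)-2-methylbut-2-enoic acid | C/C=C(/C)C(=O)O | starting material
41 | methyl 8β-acetoxy-3α-angeloyloxyeudesma-4,11(13)-dien-12-oate | C[C@]12CC[C@@H](OC(=O)/C(C)=C\C)C(C)=C1C[C@H](C(=C)C(=O)OC)[C@H](OC(C)=O)C2 | intermediate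
42 | dioxygen | O=O | starting material
43 | methyl 8β-acetoxy-3α-angeloyloxy-5α-hydroperoxyeudesma-4(15),11(13)-dien-12-oate (CNP0116769.2) | C=C(C(=O)OC)[C@H]1C[C@@]2(OO)C(=C)[C@H](OC(=O)/C(C)=C\C)CC[C@]2(C)C[C@H]1OC(C)=O | target

Total step count: 18. Longest linear sequence: 18 steps (1 to 43, fully linear).

Steps most likely to fail

Step 9. After hydrogen-atom transfer the C4 radical may be reduced before the ring opens. Slow capture of the primary C14 radical may also let it re-close and reopen toward the ring-fusion C5–C10 bond, which enlarges the ring. The fallback sets out from 16 and comes back at 19, and it opens the ring from the ketone instead of from the alkene. Bu3SnH with AIBN in benzene at 80 °C forms the O-stannyl ketyl of the cyclopropyl ketone, which cleaves the same C5–C14 bond; hydrogen transfer to C14 gives the methyl and leaves the tin enolate. Me3SiCl traps this as the C4=C5 trimethylsilyl enol ether F1. MeLi followed by PhNTf2 converts it into the enol triflate F2, and Me2CuLi replaces the triflate by methyl to give 19.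

Step 6. Oxygen transfer to the enolate may show poor facial selectivity and deliver the 3β-hydroxy epimer. The fallback sets out from 11 and comes back at 14, and it sets C3 by inversion instead of by face selection. The 3β-hydroxy ketone F3 is separated and treated under Mitsunobu conditions (4-nitrobenzoic acid, PPh3, DIAD); displacement α to the carbonyl is fast and gives the 3α-(4-nitrobenzoate) F4. Methanolysis with K2CO3 in MeOH at 0 °C then returns 14.

Step 14. The cis-hydroxy acid or its methyl ester may re-close to the lactone, or hydroxide may add to the methylene lactone, before the C8 oxygen is capped. The fallback sets out from 21 and comes back at 38, and it never has a C12 ester next to a free C8 hydroxyl.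
- Alkylation of 21 with allyl bromide (LiN(i-Pr)2, then NaOMe equilibration) gives the 7β-allyl ketone F5.
- Reduction with LiBH(s-Bu)3 gives the 8β-alcohol F6, and Ac2O/DMAP gives the acetate F7.
- Lemieux–Johnson cleavage (OsO4 cat., NaIO4, 2,6-lutidine) of the terminal alkene, which should react far faster than the hindered tetrasubstituted one, gives the aldehyde F8.
- Amine-catalysed α-methylenation with aqueous formaldehyde (pyrrolidine, propionic acid) gives the 2-substituted acrolein F9.
- Pinnick oxidation (NaClO2, NaH2PO4, 2-methyl-2-butene) gives the acrylic acid F10, and Me3SiCHN2 gives 38.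

Further compounds
F1 | step 9 | 4-(trimethylsilyloxy)-3α-(tert-butyldimethylsilyloxy)-11,12,13,15-tetranoreudesm-4-en-8-one ethylene ketal (C4=C5 silyl enol ether, 10β-methyl) | C[C@]12CC[C@@H](O[Si](C)(C)C(C)(C)C)C(O[Si](C)(C)C)=C1CCC3(OCCO3)C2
F2 | step 9 | corresponding C4 enol trifluoromethanesulfonate | C[C@]12CC[C@@H](O[Si](C)(C)C(C)(C)C)C(OS(=O)(=O)C(F)(F)F)=C1CCC3(OCCO3)C2
F3 | step 6 | 3β-hydroxy-5β,10β-methanodecalin-4-one with C8 dioxolane | C1C[C@@]23C[C@]2(CC14OCCO4)CC[C@H](O)C3=O
F4 | step 6 | 3α-(4-nitrobenzoyloxy)-5β,10β-methanodecalin-4-one with C8 dioxolane | C1C[C@@]23C[C@]2(CC14OCCO4)CC[C@@H](OC(=O)c1ccc(cc1)[N+](=O)[O-])C3=O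
F5 | step 14 | 7β-allyl-3α-(tert-butyldimethylsilyloxy)-11,12,13-trinoreudesm-4-en-8-one | C[C@]12CC[C@@H](O[Si](C)(C)C(C)(C)C)C(C)=C1C[C@H](CC=C)C(=O)C2
F6 | step 14 | 7β-allyl-3α-(tert-butyldimethylsilyloxy)-11,12,13-trinoreudesm-4-en-8β-ol | C[C@]12CC[C@@H](O[Si](C)(C)C(C)(C)C)C(C)=C1C[C@H](CC=C)[C@H](O)C2
F7 | step 14 | 8β-acetate of F6 | C[C@]12CC[C@@H](O[Si](C)(C)C(C)(C)C)C(C)=C1C[C@H](CC=C)[C@H](OC(C)=O)C2
F8 | step 14 | 8β-acetoxy-3α-(tert-butyldimethylsilyloxy)-13-noreudesm-4-en-12-al | C[C@]12CC[C@@H](O[Si](C)(C)C(C)(C)C)C(C)=C1C[C@H](CC=O)[C@H](OC(C)=O)C2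
F9 | step 14 | 8β-acetoxy-3α-(tert-butyldimethylsilyloxy)eudesma-4,11(13)-dien-12-al | C[C@]12CC[C@@H](O[Si](C)(C)C(C)(C)C)C(C)=C1C[C@H](C(=C)C=O)[C@H](OC(C)=O)C2
F10 | step 14 | 8β-acetoxy-3α-(tert-butyldimethylsilyloxy)eudesma-4,11(13)-dien-12-oic acid | C[C@]12CC[C@@H](O[Si](C)(C)C(C)(C)C)C(C)=C1C[C@H](C(=C)C(=O)O)[C@H](OC(C)=O)C2
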